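**Retrosynthetic overview**

- The strategy rests on C2 of the chroman (ring C), the only stereocenter: a tertiary C–H carbon between O1 and C1' of ring B. It is made by adding H2 across the flat C2=C3 enol ether of a 2-aryl-4H-chromene.
- The two prenyl groups at C2' and C3' of ring B would also be hydrogenated, so they are carried as bromines and installed last by a double Suzuki coupling; MOM ethers mask 7-OH, 4'-OH and 5'-OH.
- The 4H-chromene comes from cyclodehydration of a 1-(ring B)-3-(2-hydroxy ring A)propan-1-one, itself from a Claisen–Schmidt condensation and conjugate reduction.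
- The ring B methyl ketone is built from 5-bromovanillin (ring bromination, demethylation, MOM protection, MeMgBr, oxidation); ring A comes from 2,4-dihydroxybenzaldehyde.
- Rings A and B are bought; ring C closes in step 9 and is saturated in step 10; no ring forms afterwards.

Key step: step 10

Remark 1: the second ring bromination is done on the non-enolisable aldehyde, not on the corresponding acetophenone, because Br2 with a Lewis acid would risk α-bromination of a methyl ketone.
Remark 2: which enantiomer of the phosphine–oxazoline ligand leads to the 2R flavan cannot be predicted with certainty for this ortho-brominated substrate; both ligand enantiomers are available, the one that delivers the 2R product is used, and the dextrorotation expected for the final product would confirm the configuration.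

**Route**

Step 1
Reactants: 1 5-bromovanillin
Product: 2 2,3-dibromo-4-hydroxy-5-methoxybenzaldehyde
Conditions: Br2, Fe powder (cat.), AcOH, rt
Reagents that add atoms: bromine, BrBr
Why: Electrophilic aromatic bromination should go to the free position para to the methoxy group rather than the crowded one between CHO and OMe, and the aldehyde cannot enolise, so no side-chain bromination competes.

Step 2
Reactants: 2 2,3-dibromo-4-hydroxy-5-methoxybenzaldehyde
Product: 3 2,3-dibromo-4,5-dihydroxybenzaldehyde
Conditions: BBr3, CH2Cl2, −78 °C → rt; then H2O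
Reagents that add atoms: none
Why: Lewis-acid cleavage of the aryl methyl ether (BBr3 demethylation, bromide attacks the activated methyl group) should free the catechol while aldehyde and aryl bromides are untouched.

Step 3
Reactants: 3 2,3-dibromo-4,5-dihydroxybenzaldehyde
Product: 4 2,3-dibromo-4,5-bis(methoxymethoxy)benzaldehyde
Conditions: MOMCl, K2CO3, acetone, 0 °C → rt
Reagents that add atoms: chloromethyl methyl ether, COCCl
Why: Williamson-type O-alkylation of the acidic, electron-poor catechol with the small, reactive MOM chloride should protect both phenols, including the one flanked by bromine.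

Step 4
Reactants: 4 2,3-dibromo-4,5-bis(methoxymethoxy)benzaldehyde
Product: 5 rac-1-[2,3-dibromo-4,5-bis(methoxymethoxy)phenyl]ethanol
Conditions: MeMgBr, THF, −78 → 0 °C; aq. NH4Cl
Reagents that add atoms: methylmagnesium bromide, C[Mg]Br
Why: Grignard addition to the aldehyde is faster than bromine–magnesium exchange with MeMgBr at low temperature; the new carbinol center is racemic and is erased in step 5.

Step 5
Reactants: 5 rac-1-[2,3-dibromo-4,5-bis(methoxymethoxy)phenyl]ethanol
Product: 6 1-[2,3-dibromo-4,5-bis(methoxymethoxy)phenyl]ethanone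
Conditions: Dess–Martin periodinane, CH2Cl2, rt
Reagents that add atoms: none
Why: Dess–Martin oxidation of the secondary benzylic alcohol should give the methyl ketone under near-neutral conditions that spare MOM ethers and aryl bromides.

Step 6
Reactants: 7 2,4-dihydroxybenzaldehyde
Product: 8 2-hydroxy-4-(methoxymethoxy)benzaldehyde
Conditions: MOMCl (1.05 equiv), K2CO3, acetone, 0 °C → rt
Reagents that add atoms: chloromethyl methyl ether, COCCl
Why: Regioselective O-alkylation: the 2-OH is hydrogen-bonded to the formyl group and less nucleophilic, so the 4-OH should be protected selectively.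

Step 7
Reactants: 6 1-[2,3-dibromo-4,5-bis(methoxymethoxy)phenyl]ethanone; 8 2-hydroxy-4-(methoxymethoxy)benzaldehyde
Product: 10 (E)-1-[2,3-dibromo-4,5-bis(methoxymethoxy)phenyl]-3-[2-hydroxy-4-(methoxymethoxy)phenyl]prop-2-en-1-one, via aldol adduct 9 (not isolated)
Conditions: KOH, EtOH/H2O, rt → 40 °C; then AcOH
Reagents that add atoms: none
Why: Claisen–Schmidt condensation: the enolate of methyl ketone 6 adds to the non-enolisable aldehyde and E1cB loss of water from 9 should give the E-enone, with MOM ethers and aryl bromides inert to hydroxide.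

Step 8
Reactants: 10 (E)-1-[2,3-dibromo-4,5-bis(methoxymethoxy)phenyl]-3-[2-hydroxy-4-(methoxymethoxy)phenyl]prop-2-en-1-one
Product: 11 1-[2,3-dibromo-4,5-bis(methoxymethoxy)phenyl]-3-[2-hydroxy-4-(methoxymethoxy)phenyl]propan-1-one
Conditions: H2 (3 bar), RhCl(PPh3)3 (5 mol %), PhMe/EtOH, 40 °C
Reagents that add atoms: none
Why: Homogeneous hydrogenation with RhCl(PPh3)3 should saturate the disubstituted enone C=C without reducing the ketone or cleaving the C–Br bonds, which a palladium-on-carbon hydrogenation would endanger.

Step 9
Reactants: 11 1-[2,3-dibromo-4,5-bis(methoxymethoxy)phenyl]-3-[2-hydroxy-4-(methoxymethoxy)phenyl]propan-1-one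
Product: 13 2-[2,3-dibromo-4,5-bis(methoxymethoxy)phenyl]-7-(methoxymethoxy)-4H-chromene, via cyclic hemiketal 12 (not isolated)
Conditions: PPTS (10 mol %), 4 Å MS, PhMe, 100 °C
Reagents that add atoms: none
Why: Acid-catalysed cyclodehydration: the phenol adds to the aryl ketone (6-exo-trig) to give hemiketal 12, which loses water through the 2-aryl oxocarbenium ion to the enol ether; pyridinium tosylate in dry toluene over sieves is expected to be too weak to cleave the aryl MOM ethers.

Step 10
Reactants: 13 2-[2,3-dibromo-4,5-bis(methoxymethoxy)phenyl]-7-(methoxymethoxy)-4H-chromene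
Product: 14 (2R)-2-[2,3-dibromo-4,5-bis(methoxymethoxy)phenyl]-7-(methoxymethoxy)chroman
Conditions: H2 (50 bar), [Ir(cod)(L)]B[C6H3(CF3)2]4 (2 mol %; cod = 1,5-cyclooctadiene, L = (S)-4-tert-butyl-2-[2-(diphenylphosphino)phenyl]-4,5-dihydrooxazole or its antipode, see remark 2), CH2Cl2, rt
Reagents that add atoms: none
Why: After hydrogenative loss of cyclooctadiene the cationic iridium dihydride binds the C2=C3 enol ether, and migratory insertion followed by reductive elimination (a trivalent/pentavalent iridium cycle) should deliver both hydrogens syn to one face, forming the C2–H and C3–H bonds. The closest known reaction type is the iridium phosphine–oxazoline catalysed asymmetric hydrogenation of 2-aryl-4H-chromenes and other unfunctionalised trisubstituted alkenes, which needs no directing group and uses the non-coordinating tetraarylborate counter-ion. No ring is closed in this step. C2 is the only new stereocenter and is controlled solely by the chiral ligand, whose oxazoline substituent blocks one quadrant so that the alkene binds with its small C3–H there and presents one enantioface. The step needs chemoselectivity for the alkene over C–Br hydrogenolysis and acetal cleavage: the bromines standing in for the prenyl groups leave C2=C3 as the only alkene, aryl bromides are inert to this catalyst, and dry CH2Cl2 at room temperature should keep the MOM ethers and the acid-sensitive enol ether intact.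

Step 11
Reactants: 14 (2R)-2-[2,3-dibromo-4,5-bis(methoxymethoxy)phenyl]-7-(methoxymethoxy)chroman; 15 prenylboronic acid pinacol ester
Product: 17 (2R)-2-[4,5-bis(methoxymethoxy)-2,3-bis(3-methylbut-2-en-1-yl)phenyl]-7-(methoxymethoxy)chroman, via mono-prenylated bromide 16 (not isolated)
Conditions: 15 (3 equiv), Pd(OAc)2 (10 mol %), SPhos (20 mol %), K3PO4, THF/H2O, 60 °C
Reagents that add atoms: prenylboronic acid pinacol ester 15, CC(C)=CCB1OC(C)(C)C(C)(C)O1
Why: Double Suzuki–Miyaura allyl–aryl coupling: a bulky dialkylbiarylphosphine on zerovalent palladium should insert into the hindered C–Br bonds (the less crowded C3'–Br is expected to react first, giving 16) and, after allyl isomerisation to the primary palladium–allyl species, transfer the prenyl group in its linear form, while C2 is not touched by the mild base.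

Step 12
Reactants: 17 (2R)-2-[4,5-bis(methoxymethoxy)-2,3-bis(3-methylbut-2-en-1-yl)phenyl]-7-(methoxymethoxy)chroman
Product: 18 (+)-(2R)-kazinol I
Conditions: ZnBr2, n-PrSH, CH2Cl2, 0 °C → rt, 10 min
Reagents that add atoms: none
Why: Lewis-acid-assisted thiolysis of the three MOM acetals: zinc activates the acetal oxygen and the soft thiol takes the methoxymethyl group, so no strong Brønsted acid is present that could cyclise the C3' prenyl group onto 4'-OH or ionise the O1–C2 bond.

**Compound list**

1 | 5-bromovanillin (3-bromo-4-hydroxy-5-methoxybenzaldehyde) | O=Cc1cc(Br)c(O)c(OC)c1 | starting material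
2 | 2,3-dibromo-4-hydroxy-5-methoxybenzaldehyde (5,6-dibromovanillin) | O=Cc1cc(OC)c(O)c(Br)c1Br | intermediate
3 | 2,3-dibromo-4,5-dihydroxybenzaldehyde | O=Cc1cc(O)c(O)c(Br)c1Br | intermediate
4 | 2,3-dibromo-4,5-bis(methoxymethoxy)benzaldehyde | O=Cc1cc(OCOC)c(OCOC)c(Br)c1Br | intermediate
5 | rac-1-[2,3-dibromo-4,5-bis(methoxymethoxy)phenyl]ethanol | CC(O)c1cc(OCOC)c(OCOC)c(Br)c1Br | intermediate
6 | 1-[2,3-dibromo-4,5-bis(methoxymethoxy)phenyl]ethanone | CC(=O)c1cc(OCOC)c(OCOC)c(Br)c1Br | intermediate
7 | 2,4-dihydroxybenzaldehyde | O=Cc1ccc(O)cc1O | starting material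
8 | 2-hydroxy-4-(methoxymethoxy)benzaldehyde | O=Cc1ccc(OCOC)cc1O | intermediate
9 | aldol adduct, rac-1-[2,3-dibromo-4,5-bis(methoxymethoxy)phenyl]-3-hydroxy-3-[2-hydroxy-4-(methoxymethoxy)phenyl]propan-1-one (not isolated) | O=C(CC(O)c1ccc(OCOC)cc1O)c1cc(OCOC)c(OCOC)c(Br)c1Br | intermediate
10 | (E)-1-[2,3-dibromo-4,5-bis(methoxymethoxy)phenyl]-3-[2-hydroxy-4-(methoxymethoxy)phenyl]prop-2-en-1-one | O=C(/C=C/c1ccc(OCOC)cc1O)c1cc(OCOC)c(OCOC)c(Br)c1Br | intermediate
11 | 1-[2,3-dibromo-4,5-bis(methoxymethoxy)phenyl]-3-[2-hydroxy-4-(methoxymethoxy)phenyl]propan-1-one | O=C(CCc1ccc(OCOC)cc1O)c1cc(OCOC)c(OCOC)c(Br)c1Br | intermediate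
12 | cyclic hemiketal, rac-2-[2,3-dibromo-4,5-bis(methoxymethoxy)phenyl]-7-(methoxymethoxy)chroman-2-ol (not isolated) | COCOc1ccc2c(c1)OC(O)(c1cc(OCOC)c(OCOC)c(Br)c1Br)CC2 | intermediate
13 | 2-[2,3-dibromo-4,5-bis(methoxymethoxy)phenyl]-7-(methoxymethoxy)-4H-chromene | Brc1c(C2=CCc3ccc(OCOC)cc3O2)cc(OCOC)c(OCOC)c1Br | intermediate
14 | (2R)-2-[2,3-dibromo-4,5-bis(methoxymethoxy)phenyl]-7-(methoxymethoxy)chroman | Brc1c([C@H]2CCc3ccc(OCOC)cc3O2)cc(OCOC)c(OCOC)c1Br | intermediate
15 | prenylboronic acid pinacol ester (4,4,5,5-tetramethyl-2-(3-methylbut-2-en-1-yl)-1,3,2-dioxaborolane) | CC(C)=CCB1OC(C)(C)C(C)(C)O1 | starting material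
16 | mono-prenylated bromide, (2R)-2-[2-bromo-4,5-bis(methoxymethoxy)-3-(3-methylbut-2-en-1-yl)phenyl]-7-(methoxymethoxy)chroman (not isolated) | Brc1c([C@H]2CCc3ccc(OCOC)cc3O2)cc(OCOC)c(OCOC)c1CC=C(C)C | intermediate
17 | (2R)-2-[4,5-bis(methoxymethoxy)-2,3-bis(3-methylbut-2-en-1-yl)phenyl]-7-(methoxymethoxy)chroman | CC(C)=CCc1c([C@H]2CCc3ccc(OCOC)cc3O2)cc(OCOC)c(OCOC)c1CC=C(C)C | intermediate
18 | (+)-(2R)-kazinol I, (2R)-2-[4,5-dihydroxy-2,3-bis(3-methylbut-2-en-1-yl)phenyl]chroman-7-ol | CC(C)=CCc1c([C@H]2CCc3ccc(O)cc3O2)cc(O)c(O)c1CC=C(C)C | target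

**Step count and risks**

Total step count: 12. Longest linear sequence: 11 steps (steps 1–5 and 7–12, from 5-bromovanillin).

Steps most likely to fail:

1. Step 10. The ortho bromine twists ring B out of the enol ether plane, so enantioface discrimination by the ligand may be poor, and the hindered alkene may hydrogenate slowly or the enol ether may decompose under the acidic iridium hydride. Fallback: the stereocenter is set by reagent-controlled ketone reduction instead. Ketone 11 is reduced with BH3·SMe2 (excess, to allow for the free phenol) and catalytic (R)-2-methyl-CBS-oxazaborolidine in THF at −20 °C, the aryl group acting as the large substituent. This should give (1S)-1-[2,3-dibromo-4,5-bis(methoxymethoxy)phenyl]-3-[2-hydroxy-4-(methoxymethoxy)phenyl]propan-1-ol F1. An intramolecular Mitsunobu etherification (PPh3, DIAD, THF, 0 °C) then closes ring C with inversion at the benzylic carbon, and the route is rejoined at flavan 14.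

2. Step 11. Both bromines sit between two ortho substituents, so the second coupling may stall, protodebromination may compete, and allyl transfer through the tertiary terminus would give reverse-prenyl isomers. Fallback: from dibromide 14, a double Stille coupling with allyltributylstannane (Pd(PPh3)4, DMF, 100 °C) should give (2R)-2-[4,5-bis(methoxymethoxy)-2,3-di(prop-2-en-1-yl)phenyl]-7-(methoxymethoxy)chroman F2, with no regiochemical ambiguity in the allyl transfer. Olefin cross-metathesis of both allyl groups with 2-methyl-2-butene (second-generation Grubbs catalyst, CH2Cl2, 40 °C) then converts them into prenyl groups and rejoins the route at compound 17.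

3. Step 12. During acetal cleavage the C3' prenyl group may cyclise onto the liberated 4'-OH to a dimethylchroman, or the O1–C2 bond para to the 4'-oxygen may ionise and erode the stereocenter. Fallback: the MOM groups are exchanged for acetates before any alkene is present, so the final deprotection is non-acidic. From 14, HCl in MeOH at 40 °C should give (2R)-2-(2,3-dibromo-4,5-dihydroxyphenyl)chroman-7-ol F3. Acetylation (Ac2O, pyridine) gives (2R)-2-(4,5-diacetoxy-2,3-dibromophenyl)chroman-7-yl acetate F4. Neutral Stille prenylation with tributyl(3-methylbut-2-en-1-yl)stannane (Pd(PPh3)4, DMF, 100 °C) gives (2R)-2-[4,5-diacetoxy-2,3-bis(3-methylbut-2-en-1-yl)phenyl]chroman-7-yl acetate F5. Hydrazinolysis of the three aryl acetates (N2H4·H2O, THF/MeOH, 0 °C) then arrives at target 18.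

**Further compounds**

F1 | step 10 | (1S)-1-[2,3-dibromo-4,5-bis(methoxymethoxy)phenyl]-3-[2-hydroxy-4-(methoxymethoxy)phenyl]propan-1-ol | O[C@@H](CCc1ccc(OCOC)cc1O)c1cc(OCOC)c(OCOC)c(Br)c1Br
F2 | step 11 | (2R)-2-[4,5-bis(methoxymethoxy)-2,3-di(prop-2-en-1-yl)phenyl]-7-(methoxymethoxy)chroman | C=CCc1c([C@H]2CCc3ccc(OCOC)cc3O2)cc(OCOC)c(OCOC)c1CC=C
F3 | step 12 | (2R)-2-(2,3-dibromo-4,5-dihydroxyphenyl)chroman-7-ol | Brc1c([C@H]2CCc3ccc(O)cc3O2)cc(O)c(O)c1Br
F4 | step 12 | (2R)-2-(4,5-diacetoxy-2,3-dibromophenyl)chroman-7-yl acetate | Brc1c([C@H]2CCc3ccc(OC(C)=O)cc3O2)cc(OC(C)=O)c(OC(C)=O)c1Br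
F5 | step 12 | (2R)-2-[4,5-diacetoxy-2,3-bis(3-methylbut-2-en-1-yl)phenyl]chroman-7-yl acetate | CC(C)=CCc1c([C@H]2CCc3ccc(OC(C)=O)cc3O2)cc(OC(C)=O)c(OC(C)=O)c1CC=C(C)C
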